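| flask | substrate | remark | time |
|---|---|---|---|
| dusk | 0.50 M | run made earlier |  |
| winter | 0.75 M | run made earlier |  |
| flask | 1.0 M |  | 10 d |

| run | time / d | intermediate B / % | target / % | substrate / % |
|---|---|---|---|---|
| dusk | 0.167 | 26 | 0 | 9 |
| dusk | 0.333 | 45 | 0 | 3 |
| dusk | 0.625 | 57 | 3 | 0 |
| dusk | 1.25 | 51 | 7 | 0 |
| dusk | 2.50 | 26 | 23 | 3 |
| dusk | 5.00 | 10 | 61 | 0 |
| dusk | 10.0 | 0 | 79 | 0 |
| winter | 0.167 | 23 | 0 | 7 |
| winter | 0.333 | 47 | 0 | 1 |
| winter | 0.625 | 62 | 2 | 0 |
| winter | 1.25 | 50 | 9 | 2 |
| winter | 2.50 | 30 | 22 | 0 |
| winter | 5.00 | 10 | 57 | 0 |
| winter | 10.0 | 0 | 79 | 0 |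

(each reading ± 2 percentage points)

* time up to 10 d at which intermediate B stands highest
* the amount of intermediate B, in percent of the substrate charged, at that time
* earliest time at which at least nineteen twentieths of that best amount are there, in d
* latest time at which they still are, in d

- the numbers in the tables scatter by 2 percentage points (one standard deviation)
- candidate steps: substrate -> intermediate A; intermediate A -> intermediate B; intermediate B -> intermediate C; intermediate C -> target; intermediate A -> side product

- The ratio of intermediate B at 2.50 d to intermediate B at 5.00 d, summed over the dusk and winter runs, is 2.80. Its logarithm over that interval gives a fall rate of 0.412 /d.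
- The two runs, at 0.50 M and 0.75 M, read alike within the scatter, so we carry their percentages to the flask at 1.0 M.
- With the peak read at 0.625 d, 0.257 is our loss number, the fall rate of intermediate B times the time of its peak. It measures what decay has cost intermediate B by the top.
- With one first-order step into an intermediate and one out of it, the peak equals the share passing through it times e to the minus the loss number. Here a further step stands upstream, so we use this as an estimate.
- The target at 10.0 d averages 79.0%, so we expect 61.1% in the flask.
- The test is the two readings at the peak, which the number did not use. They average 59.5%, with a scatter of 2 percentage points on each. The number holds no rise, so it gives no window.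
- The forecast gives 0.71 d, 60%, 0.5 d and 1 d, starting from “Substrate falls the same way at 0.50 and 0.75 M”. Its peak time put into our number gives 59.0%.
- The flask gives 0.681 d, 59.8%, 0.487 d and 0.950 d, and the forecast holds within the margins.

    substrate → intermediate A (k = 0.650 /h)
    intermediate A → intermediate B (k = 0.130 /h)
    intermediate B → intermediate C (k = 0.0220 /h)
    intermediate C → target (k = 0.0210 /h)
    intermediate A → side product (k = 0.0270 /h)

- In the flask, intermediate A goes to intermediate B with a half-life of 0.22 d, shorter than the 1.3 d of intermediate B going to intermediate C. At 0.681 d the flask's constant for intermediate B going to intermediate C, 0.022 /h, makes the loss number 0.360, larger than the 0.281 from the fall rate read in the runs. With the flask's 82.8% of target at 100 d as the share, the number gives 57.8% against the flask's 59.8%. The number from the runs gives 61.1% for the neighbour flask charged with 0.60 M, and that flask reaches 59.8%.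

The numbers in the tables are simulated from invented constants; the scatter is artificial.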